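Time is the question here: we stop a row of flasks, differing in the charge of G, at 25 h and ask how much Z stands in each.

| setting | west | north | north-west | south-east |
|---|---|---|---|---|
| G | 0.0030 M | 0.0040 M | 0.0060 M | 0.010 M |
| L | 5.00 mM | 5.00 mM | 5.00 mM | 5.00 mM |
| time | 25 h | 25 h | 25 h | 25 h |

    L → X (k1 = 1.8 × 10⁻⁵ s⁻¹)
    G → Z (k2 = 9.4 × 10⁻⁶ s⁻¹)
    G ⇌ L (K3 = 0.38, k3 = 7.4 × 10⁻⁶ s⁻¹)
    Z ⇌ X (K4 = 1.6, k4 = 1.0 × 10⁻⁶ s⁻¹)

- [Z] at the end for west, north, north-west, south-east, in this order
- how the row runs (rises, then falls / rises all the way / hardly changes / falls, then rises / falls all the way)

- "hardly changes" means that all values lie within two and a half points (for a concentration: within two and a half percent of the largest)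
- run time (west): 25 h

Every step here is first order, so the charges of G and L act independently and their contributions to Z add up. The end value is therefore [Z] = s × (G charged) + b × (L charged), and we need the numbers s and b.

G and L feed each other. The back constant of step 3 is k3/K3 = 1.95 × 10⁻⁵ s⁻¹, so G leaves its pool with a total constant of 1.68 × 10⁻⁵ s⁻¹ and L with 3.75 × 10⁻⁵ s⁻¹. Such a coupled pair falls as a sum of two exponentials, with rate constants λ from a quadratic: 1.13 × 10⁻⁵ s⁻¹ and 4.30 × 10⁻⁵ s⁻¹. Up to the stop, each exponential encloses an area, one minus e^(−λt), divided by λ: 15.7 h for the slow one and 6.33 h for the fast one. A charge of G puts a weight of 0.826 on the slow exponential and the remainder on the fast one. Multiplying the area under the G curve by k2 gives the Z formed: 0.476 per mole of G charged and 0.195 per mole of L charged.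

The exchange Z ⇌ X relaxes with a half-life of 118 h in west, longer than the 25 h run, so we treat it as a correction. Z loses k4 times the area under its own curve and gains k4/K4 times the area under the X curve, both taken from the uncorrected curves. A mole of G charged gives areas of 7.11 h for Z and 1.64 h for X, so the correction is −0.0219. A mole of L charged gives 2.25 h and 9.04 h, so its correction is 0.0122.

That gives the yield per charge, s = 0.454, the moles of Z standing at the stop per mole of G charged, and likewise b = 0.207 for L. Our row is 0.00240 M, 0.00285 M, 0.00376 M and 0.00558 M, and it climbs throughout, since s is above zero.

The forecast gives 0.0024 M, 0.00285 M, 0.00376 M and 0.00558 M, and says the row rises all the way; its reckoning starts from the statement “All steps are first order, so the system is linear”. It rests on the same linear sum as our reckoning, so their closeness tests nothing.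

The simulation gives 0.00240 M, 0.00285 M, 0.00376 M and 0.00558 M, and the row rises all the way. In west the local order in G, the percent change of [Z] per percent of G, is 0.57. Since [Z] is a sum, that order is the share of Z owed to the G charge, s times the G charged over [Z], which in west is 0.568. In south-east the share reckoned this way is 0.814, and the local order there stands at 0.82.

The constants used here were set for the occasion; the result is computed.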